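Altisin is disconnected at the O1–C2 bond of ring C. Ring A carries three adjacent oxygens (O1 on C8a, then the C8 and C7 methoxy groups) and a separate oxygen at C5, which maps onto 3,4,5-trimethoxyphenol acylated ortho to its hydroxyl. The key step uses this: ICl activates an aryl alkynyl ketone, the methoxy oxygen that is to become O1 adds to C2 and sheds its methyl group, and ring C closes as a 3-iodochromone in one operation. The precursor is the ynone 2-[3-(2,6-dimethoxyphenyl)prop-2-ynoyl]-3,4,5-trimethoxyphenyl pivalate, whose future C5 hydroxyl is masked as a non-nucleophilic, ring-deactivating ester so that only the methoxy oxygen can cyclize.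

Key step: step 6

Remark: the acid chloride is used crude after evaporation and the deiodinated ester is cleaved in the same flask, so both are treated as non-isolated intermediates. No compound in the route has a stereocentre.

Step 1
Reactants: 1 3,4,5-trimethoxyphenol
Product: 2 6-hydroxy-2,3,4-trimethoxybenzaldehyde
Conditions: POCl3, DMF, 0 °C to rt; then aq. NaOAc
Reagents that add atoms: N,N-dimethylformamide, CN(C)C=O; water, O
Why: Vilsmeier–Haack formylation, in which the chloroiminium ion attacks ortho to the hydroxyl (the two free ring positions are equivalent, so only one aldehyde can form) and the iminium salt is hydrolysed on work-up.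

Step 2
Reactants: 2 6-hydroxy-2,3,4-trimethoxybenzaldehyde; 3 pivaloyl chloride
Product: 4 2-formyl-3,4,5-trimethoxyphenyl pivalate
Conditions: Et3N, DMAP (cat.), CH2Cl2, 0 °C to rt
Reagents that add atoms: none
Why: DMAP-catalysed O-acylation of the phenol (nucleophilic acyl substitution) should give a hindered aryl ester that makes this oxygen a poor nucleophile and withstands the oxidation, acid chloride formation and ICl steps that follow.

Step 3
Reactants: 4 2-formyl-3,4,5-trimethoxyphenyl pivalate
Product: 5 2,3,4-trimethoxy-6-(pivaloyloxy)benzoic acid
Conditions: NaClO2, NaH2PO4, 2-methyl-2-butene, t-BuOH/H2O, rt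
Reagents that add atoms: sodium chlorite, [Na+].[O-]Cl=O
Why: Pinnick oxidation converts the aldehyde into the acid under buffered, weakly acidic conditions that leave the aryl pivalate intact, while 2-methyl-2-butene traps HOCl before it can chlorinate the electron-rich ring.

Step 4
Reactants: 6 2,6-dimethoxybenzaldehyde
Product: 7 2-ethynyl-1,3-dimethoxybenzene
Conditions: dimethyl (1-diazo-2-oxopropyl)phosphonate, K2CO3, MeOH, 0 °C to rt
Reagents that add atoms: dimethyl (1-diazo-2-oxopropyl)phosphonate (Ohira–Bestmann reagent), COP(=O)(OC)C(=[N+]=[N-])C(C)=O
Why: Ohira–Bestmann variant of the Seyferth–Gilbert homologation, in which methanolysis of the acetyl group frees the diazomethylphosphonate anion, this adds to the non-enolizable aldehyde, and the diazoalkene loses N2 with a 1,2-hydrogen shift to give the terminal alkyne.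

Step 5
Reactants: 5 2,3,4-trimethoxy-6-(pivaloyloxy)benzoic acid; 7 2-ethynyl-1,3-dimethoxybenzene
Product: 9 2-[3-(2,6-dimethoxyphenyl)prop-2-ynoyl]-3,4,5-trimethoxyphenyl pivalate, via acid chloride 8 (not isolated)
Conditions: (COCl)2, DMF (cat.), CH2Cl2, 0 °C to rt, evaporate; then 7, PdCl2(PPh3)2 (cat.), CuI (cat.), Et3N, THF, rt
Reagents that add atoms: none
Why: Acid chloride formation followed by acyl Sonogashira coupling (oxidative addition of zerovalent palladium into the C–Cl bond, transmetalation from the copper acetylide, reductive elimination) should give the ynone at room temperature without harming the aryl ester, and with no free phenol present the ynone cannot cyclize early.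

Step 6
Reactants: 9 2-[3-(2,6-dimethoxyphenyl)prop-2-ynoyl]-3,4,5-trimethoxyphenyl pivalate
Product: 10 2-(2,6-dimethoxyphenyl)-3-iodo-7,8-dimethoxy-4-oxo-4H-chromen-5-yl pivalate
Conditions: ICl (1.2 equiv), CH2Cl2, −78 °C, dark; aq. Na2S2O3
Reagents that add atoms: iodine monochloride, ClI
Why: ICl transfers an iodonium ion to the ynone triple bond; the methoxy oxygen ortho to the ketone (the one between the acyl-bearing carbon and the neighbouring methoxy group, the future O1) attacks the alkyne carbon remote from the carbonyl (future C2) anti to iodine, and chloride then takes the methyl group from the resulting aryl methyl oxonium ion in an SN2 step, releasing chloromethane and the neutral 3-iodochromone. The closest known reaction type is the ICl-induced demethylative iodocyclization of ortho-methoxyaryl alkynyl ketones to 3-iodochromones. Ring C is closed in the 6-endo-dig mode, preferred over 5-exo-dig because the ynone is polarized so that iodine bonds to the carbon next to the carbonyl while positive charge builds at the aryl-bearing carbon, where the 2,6-dimethoxyphenyl group stabilizes it. No stereocentre is formed. The step needs chemoselectivity among the oxygens and between alkyne and arenes: the second ortho oxygen of the aroyl ring is an ester whose lone pair is tied up in the pivaloyl carbonyl and which has no alkyl group to lose, the ring B methoxy groups can reach only the electronically mismatched carbonyl-adjacent alkyne carbon, and ring iodination is held back by the low temperature, the near-stoichiometric ICl and the deactivation of ring A by its acyl and acyloxy substituents.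

Step 7
Reactants: 10 2-(2,6-dimethoxyphenyl)-3-iodo-7,8-dimethoxy-4-oxo-4H-chromen-5-yl pivalate
Product: 12 altisin (2-(2,6-dimethoxyphenyl)-5-hydroxy-7,8-dimethoxy-4H-chromen-4-one), via deiodinated flavone pivalate 11 (not isolated)
Conditions: Pd(PPh3)4 (cat.), HCO2Na, DMF, 100 °C; then K2CO3, MeOH, rt to 40 °C; aq. HCl work-up
Reagents that add atoms: none
Why: Palladium-catalysed formate hydrodehalogenation (oxidative addition into the C3–I bond, formate exchange, decarboxylation to a palladium hydride, reductive elimination) should replace iodine by hydrogen, and base-mediated transesterification in methanol then frees the C5 hydroxyl, with the four methyl ethers inert to both stages.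

Compound list
1 | 3,4,5-trimethoxyphenol | COc1cc(O)cc(OC)c1OC | starting material
2 | 6-hydroxy-2,3,4-trimethoxybenzaldehyde | COc1cc(O)c(C=O)c(OC)c1OC | intermediate
3 | pivaloyl chloride (2,2-dimethylpropanoyl chloride) | CC(C)(C)C(Cl)=O | starting material
4 | 2-formyl-3,4,5-trimethoxyphenyl pivalate | COc1cc(OC(=O)C(C)(C)C)c(C=O)c(OC)c1OC | intermediate
5 | 2,3,4-trimethoxy-6-(pivaloyloxy)benzoic acid | COc1cc(OC(=O)C(C)(C)C)c(C(=O)O)c(OC)c1OC | intermediate
6 | 2,6-dimethoxybenzaldehyde | COc1cccc(OC)c1C=O | starting material
7 | 2-ethynyl-1,3-dimethoxybenzene | COc1cccc(OC)c1C#C | intermediate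
8 | 2,3,4-trimethoxy-6-(pivaloyloxy)benzoyl chloride | COc1cc(OC(=O)C(C)(C)C)c(C(Cl)=O)c(OC)c1OC | intermediate (not isolated)
9 | 2-[3-(2,6-dimethoxyphenyl)prop-2-ynoyl]-3,4,5-trimethoxyphenyl pivalate | COc1cccc(OC)c1C#CC(=O)c1c(OC)c(OC)c(OC)cc1OC(=O)C(C)(C)C | intermediate
10 | 2-(2,6-dimethoxyphenyl)-3-iodo-7,8-dimethoxy-4-oxo-4H-chromen-5-yl pivalate | COc1cccc(OC)c1-c1oc2c(OC)c(OC)cc(OC(=O)C(C)(C)C)c2c(=O)c1I | intermediate
11 | 2-(2,6-dimethoxyphenyl)-7,8-dimethoxy-4-oxo-4H-chromen-5-yl pivalate | COc1cccc(OC)c1-c1cc(=O)c2c(OC(=O)C(C)(C)C)cc(OC)c(OC)c2o1 | intermediate (not isolated)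
12 | altisin, 2-(2,6-dimethoxyphenyl)-5-hydroxy-7,8-dimethoxy-4H-chromen-4-one | COc1cccc(OC)c1-c1cc(=O)c2c(O)cc(OC)c(OC)c2o1 | target

Total step count: 7. Longest linear sequence: 6 steps (steps 1, 2, 3, 5, 6 and 7, from 1 through 2, 4, 5, 9 and 10 to 12); step 4 supplies alkyne 7 in a one-step branch.

Steps most likely to fail

Step 6. Electrophilic iodination of the electron-rich rings, or plain addition of ICl across the triple bond, may outpace ring closure, and the doubly ortho-substituted aroyl group may slow the approach of the methoxy oxygen. The fallback forms the O1–C2 bond without an external electrophile. Starting from ynone 9, BCl3 (CH2Cl2, −78 to 0 °C) should remove only the methyl group of the methoxy ortho to the ketone, through a six-membered boron chelate, to give 2-[3-(2,6-dimethoxyphenyl)prop-2-ynoyl]-3-hydroxy-4,5-dimethoxyphenyl pivalate F1. TfOH in CH2Cl2 should then promote 6-endo cyclization of this ortho-alkynoylphenol to flavone pivalate 11, where the route is rejoined for the K2CO3/MeOH stage of step 7.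

Step 5. The hindered, electron-rich acid chloride may hydrolyse or decarbonylate faster than it couples, while the alkyne is consumed by oxidative dimerization. The fallback builds the ketone carbon from carbon monoxide instead. Phenol 1 is iodinated ortho to the hydroxyl with N-iodosuccinimide (MeCN, 0 °C) to 2-iodo-3,4,5-trimethoxyphenol F2, which is acylated with pivaloyl chloride 3 (Et3N, DMAP, CH2Cl2) to 2-iodo-3,4,5-trimethoxyphenyl pivalate F3. Carbonylative Sonogashira coupling of F3 with alkyne 7 (PdCl2(PPh3)2, CuI, CO at 1 atm, Et3N, THF) returns to the route at ynone 9.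

Step 7. Palladium hydride chemistry may stall at the crowded C3–I bond, which sits between the carbonyl and the 2,6-dimethoxyphenyl group, or may reduce the C2–C3 double bond of the pyranone. The fallback removes the iodine from 10 by a radical chain reduction with (Me3Si)3SiH and AIBN in toluene at 80 °C, giving 11, which rejoins the route for the K2CO3/MeOH stage. This fallback makes no compound outside the list (F0).

Further compounds
F1 | step 6 | 2-[3-(2,6-dimethoxyphenyl)prop-2-ynoyl]-3-hydroxy-4,5-dimethoxyphenyl pivalate | COc1cccc(OC)c1C#CC(=O)c1c(O)c(OC)c(OC)cc1OC(=O)C(C)(C)C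
F2 | step 5 | 2-iodo-3,4,5-trimethoxyphenol | COc1cc(O)c(I)c(OC)c1OC
F3 | step 5 | 2-iodo-3,4,5-trimethoxyphenyl pivalate | COc1cc(OC(=O)C(C)(C)C)c(I)c(OC)c1OC
F0 | step 7 | none | none
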